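# Proposed total synthesis of gericudranin D (17)

## Analysis of the target

Gericudranin D (17) is a flavanonol. Ring A is a fully substituted, phloroglucinol-type benzene carrying O1 at C8a, hydroxyls at C5 and C7, 4-hydroxybenzyl groups at C6 and C8, and the carbonyl carbon C4 at C4a; ring C is the dihydropyranone and ring B is a 4-hydroxyphenyl group on C2. The two stereocentres C2 (R) and C3 (R) are adjacent and trans, with the aryl group and the hydroxyl both equatorial on the half-chair of ring C, which is the thermodynamically preferred arrangement. The C4 ketone is both a β-aryloxy ketone and an α-hydroxy ketone: base can open ring C by cleavage of O1–C2 or enolise C3, and oxidants can take the ketol on to the flavonol. Five free phenols, two electron-rich diarylmethane CH2 groups and the benzylic C2–O1 bond make the compound sensitive to air, strong acid and oxidants, so the phenols are best carried as benzyl ethers and released last under neutral conditions. The difficulty lies in ring A, where six positions must be filled and three oxygens told apart, and in setting C2 absolutely without ever forming an enolate next to it. The route rests on one feature: O1 and C4 sit on adjacent carbons of ring A (C8a and C4a) and C2 is β to the C3–C4 unit. An ortho-hydroxybenzaldehyde can therefore supply O1, C8a, C4a and C4, and a cinnamaldehyde can supply C2, C3 and ring B, the two being joined across O1–C2 and C3–C4.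

## Retrosynthetic reasoning

**17 from 16.** The six O–benzyl bonds of 16 (five phenolic, one at O3) are cut last. Hydrogenolysis is neutral, so the base-labile β-aryloxy ketone and the free phenols appear only in the final operation.

**16 from 15, and 15 from 13 through 14.** The C4 carbonyl is traced to the C4 carbinol of 15, and the O3–benzyl bond of 15 to the free 3,4-diol 13 by way of its tin acetal 14. Capping O3 first means the oxidant does not have to distinguish two secondary hydroxyls and cannot cleave the glycol. The extra benzyl group costs nothing, since it leaves with the others at the end.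

**13 from 12.** The C3–O and C4–O bonds are cut together, leading to the 2H-chromene 12. A syn-dihydroxylation has to deliver both oxygens to the face of the C3=C4 bond opposite the C2 aryl group; this fixes C3 relative to C2 without an enolate.

**12 from 11.** A formyl carbon is put back on C3, giving the chromene-3-carbaldehyde 11. This carbon is the price of the annulation that builds ring C; the forward step has to excise it while leaving the alkene in place and C2 untouched.

**11 from 7 and 10 (key disconnection).** O1–C2 and C3–C4 are cut. This divides the molecule into the hexasubstituted salicylaldehyde 7 (all of ring A plus C4) and the enal 10 (C2, C3, the formyl carbon and ring B). No other cut gives two pieces of such similar size that are each one or two steps from commercial material, and it places the only catalyst-controlled stereocentre, C2, in the bond-forming event. The forward reaction must add the phenol oxygen to the β-carbon of 10 on one face and then close ring C by aldol condensation.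

**7 from 3 and 4, and 3 from 1.** The two aryl–CH2 bonds (to C6 and C8 of the target) are cut, leading to the dibenzyl ether 3 and two molecules of the benzylic alcohol 4. The only two free positions of 3 are the two sites wanted, so electrophilic benzylation needs no regiocontrol. 3 in turn comes from the symmetrical triol 1 by cutting two O–benzyl bonds; the hydrogen bond to the formyl group keeps the third oxygen free and so distinguishes the future O1.

**10 from 8 and 9.** The C=C bond of the enal is cut to the aryl aldehyde 8 and the two-carbon ylide 9, a one-step homologation.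

## Alternatives that were turned down

**Alternative 1:** Here ring A itself is disconnected (C8a–C8, C6–C7 and C4a–C8a), so the benzene ring is assembled from a four-carbon and a two-carbon piece. In the forward sense the cyclobutenone A2 is heated with the siloxyalkyne A3. Four-electron ring opening of A2, [2+2] addition of A3, a second four-electron opening and a six-electron closure with tautomerisation (Danheiser benzannulation) would give the pentasubstituted phenol A1.
- For it: every substituent of ring A is placed by the connectivity of A2 and A3. O1 emerges as the only free hydroxyl while O5 and O7 are silylated, so the three oxygens are told apart by construction. On this point it is stronger than the chosen route, which relies on the hydrogen bond in 1 to leave one phenol free.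
- Against it: A2 and A3 are each several steps from commercial material and A3 is moisture-sensitive, whereas the same substitution pattern is reached here in two steps because ring A is a symmetrical phloroglucinol. A1 also still lacks C2, C3, C4, ring B and both stereocentres, so a second, stereocontrolled annulation would have to follow.
- Comparison: the effort would go into the easy part of the molecule and the route would be clearly longer. The chosen strategy buys ring A and spends its key step on ring C and C2.

**Alternative 2:** The cut is C4–C4a, opening ring C between the carbonyl carbon and ring A. This leads back to the aryloxy acid A5, in which C2 and C3 (both R) are already in place. In the forward sense the carboxyl group of A5 is activated and acylates the single free position of ring A in a Friedel–Crafts closure to give the 3-acetoxychromanone A4.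
- For it: the closure delivers C3–O and C4=O at their final oxidation levels together with both stereocentres, its regiochemistry is unambiguous, and no carbon has to be removed afterwards. In economy after ring closure it is superior to the chosen route, which needs four further operations on ring C.
- Against it: the O1–C2 ether bond of A5 would have to be made at a secondary benzylic carbon bearing a 4-alkoxyphenyl group, with a phenol oxygen flanked by a benzyl group as the nucleophile; substitution at such a centre tends to ionise and lose configuration. The same 4-alkoxybenzylic aryl ether must then survive the acidic acylation medium, where ionisation at C2 or β-elimination of the aryloxide from the activated acid would erase C2, and where the α-acetoxy centre can epimerise.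
- Comparison: the chosen strategy forms O1–C2 under nearly neutral amine catalysis with catalyst control and joins two simple aldehydes in one operation. The price is the later decarbonylation and oxidation sequence.

**Alternative 3:** The cut is C2–C3, leading back to the α-diazoketone A7, which carries three identical 4-benzyloxybenzyl ethers. In the forward sense the chiral dirhodium tetracarboxylate Rh2(PTTL)4 (enantiomer as required for A6) decomposes A7 and the carbene at C3 inserts into a benzylic C–H bond of an ortho ether, closing ring C as the flavanone A6 and setting C2.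
- For it: A7 has a mirror plane through the acyl group, so either ortho ether can react. The C–H bond is activated by oxygen and by the donor aryl group, the stereocentre is set catalytically, and the approach is as convergent as the chosen one.
- Against it: six-membered insertion must compete with attack of the carbene on the ether oxygen followed by a [1,2]-benzyl shift, and with addition to the many electron-rich arenes. Acceptor-only carbenes usually give modest enantiocontrol. A6 also has no oxygen at C3; it would have to be introduced through enolisation of a β-aryloxy ketone, the operation most prone to open ring C and lose C2.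
- Comparison: the chosen strategy brings in the C3 oxygen by dihydroxylation of an alkene and never enolises next to C2, and its key step belongs to an established reaction type, whereas the insertion would be poorly precedented on so crowded a ring.

Key step: step 4

## Route

Assumption: the (S)-diphenylprolinol silyl ether is taken to shield the Re face of the iminium β-carbon (C2), as in its other conjugate additions to cinnamaldehydes, so that oxygen adds to the Si face and C2 of 11 is R; should the sense prove opposite, the (R)-catalyst is used with no other change.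

Step 1
Reactants: 1 2,4,6-trihydroxybenzaldehyde
Product: 3 2,4-bis(benzyloxy)-6-hydroxybenzaldehyde, via 4-O-benzyl monoether 2 (not isolated)
Conditions: BnBr (2.05 equiv), K2CO3 (2.2 equiv), DMF, 0 °C to rt
Reagents that add atoms: benzyl bromide, BrCc1ccccc1
Why: Williamson ether synthesis; the para hydroxyl is the most acidic and reacts first, one ortho hydroxyl follows, and the last ortho hydroxyl is held in a hydrogen bond to the formyl oxygen and is the least nucleophilic, so alkylation should stop at the diether when the halide is limited to two equivalents.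

Step 2
Reactants: 3 2,4-bis(benzyloxy)-6-hydroxybenzaldehyde; 4 [4-(benzyloxy)phenyl]methanol
Product: 7 4,6-bis(benzyloxy)-3,5-bis[4-(benzyloxy)benzyl]-2-hydroxybenzaldehyde, via 3-monobenzyl aldehyde 5 (not isolated), via 5-monobenzyl aldehyde 6 (not isolated)
Conditions: 4 (2.2 equiv in all, slow addition), Sc(OTf)3 (10 mol %), MeNO2, rt to 40 °C
Reagents that add atoms: [4-(benzyloxy)phenyl]methanol as the second equivalent of 4, OCc1ccc(OCc2ccccc2)cc1
Why: Twofold Friedel–Crafts benzylation that consumes two molecules of 4 per molecule of 3 and releases only water; Sc(OTf)3 ionises the 4-alkoxybenzylic alcohol and the cation attacks the two free positions of 3 in turn (through 5 or 6), each position being ortho/para to three oxygen donors and meta to the formyl group. No other arene position in the mixture is comparably nucleophilic, and benzyl aryl ethers tolerate catalytic Sc(OTf)3.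

Step 3
Reactants: 8 4-(benzyloxy)benzaldehyde; 9 (triphenylphosphoranylidene)acetaldehyde
Product: 10 (E)-3-[4-(benzyloxy)phenyl]prop-2-enal
Conditions: 9 (1.1 equiv), toluene, 80 °C
Reagents that add atoms: none
Why: Wittig olefination with a stabilised ylide, which is E-selective; the ylide is kept near one equivalent to limit a second homologation of the product enal.

Step 4
Reactants: 7 4,6-bis(benzyloxy)-3,5-bis[4-(benzyloxy)benzyl]-2-hydroxybenzaldehyde; 10 (E)-3-[4-(benzyloxy)phenyl]prop-2-enal
Product: 11 (2R)-5,7-bis(benzyloxy)-6,8-bis[4-(benzyloxy)benzyl]-2-[4-(benzyloxy)phenyl]-2H-chromene-3-carbaldehyde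
Conditions: 10 (1.5 equiv), (S)-2-[diphenyl(trimethylsilyloxy)methyl]pyrrolidine (20 mol %), 2-nitrobenzoic acid (20 mol %), 4 Å MS, toluene, rt, dark
Reagents that add atoms: none
Why: Condensation of 10 with the secondary amine gives an E-configured, s-trans iminium ion whose Re face at the β-carbon (C2) is covered by the diphenyl(trimethylsilyloxy)methyl group, so the phenol oxygen of 7 adds reversibly from the Si face and forms O1–C2 with R configuration. The enamine so generated holds its nucleophilic carbon (C3) next to the ortho formyl carbon (C4) and closes ring C by a 6-exo-trig (enolexo) intramolecular aldol addition that forms C3–C4. Dehydration of the aldol adduct gives the conjugated iminium ion of 11, and its hydrolysis returns the catalyst; the dehydration withdraws the oxa-Michael adduct from its equilibrium and so fixes C2, the only stereocentre formed. The closest known reaction type is the amine-catalysed enantioselective domino oxa-Michael/aldol condensation of salicylaldehydes with cinnamaldehydes to 2-aryl-2H-chromene-3-carbaldehydes. The step needs enantiofacial selectivity at C2, which is catalyst-controlled, and 1,4- rather than 1,2-addition of the phenol, which iminium activation and the reversibility of hemiaminal formation provide. In the substrate the ortho relationship of OH and CHO makes the aldol intramolecular, and the fully substituted ring A leaves no arene position open to competing C-alkylation by the iminium ion. Both partners are electron-rich and the reacting groups of 7 are flanked by substituents, hence the high catalyst loading, the molecular sieves and the exclusion of light.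

Step 5
Reactants: 11 (2R)-5,7-bis(benzyloxy)-6,8-bis[4-(benzyloxy)benzyl]-2-[4-(benzyloxy)phenyl]-2H-chromene-3-carbaldehyde
Product: 12 (2S)-5,7-bis(benzyloxy)-6,8-bis[4-(benzyloxy)benzyl]-2-[4-(benzyloxy)phenyl]-2H-chromene
Conditions: RhCl(PPh3)3 (1.1 equiv), toluene, 80–90 °C, Ar, dark
Reagents that add atoms: none
Why: Tsuji–Wilkinson decarbonylation; oxidative addition of monovalent rhodium into the formyl C–H bond, extrusion of CO and C–H reductive elimination replace CHO by H without moving the alkene. C2 is not involved; its descriptor becomes S only because C3 now ranks below the aryl group.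

Step 6
Reactants: 12 (2S)-5,7-bis(benzyloxy)-6,8-bis[4-(benzyloxy)benzyl]-2-[4-(benzyloxy)phenyl]-2H-chromene
Product: 13 (2R,3S,4S)-5,7-bis(benzyloxy)-6,8-bis[4-(benzyloxy)benzyl]-2-[4-(benzyloxy)phenyl]chromane-3,4-diol
Conditions: OsO4 (5 mol %), NMO (1.5 equiv), acetone/H2O, 0 °C to rt
Reagents that add atoms: osmium tetroxide, O=[Os](=O)(=O)=O; N-methylmorpholine N-oxide, C[N+]1([O-])CCOCC1
Why: Catalytic syn-dihydroxylation of a cis-disubstituted, styrene-type alkene. The osmium reagent approaches C3=C4 from the face opposite the C2 aryl group, so both hydroxyls end up trans to that group (C3 S, C4 S; 2,3-trans-3,4-cis), as is usual for 2-aryl-2H-chromenes.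

Step 7
Reactants: 13 (2R,3S,4S)-5,7-bis(benzyloxy)-6,8-bis[4-(benzyloxy)benzyl]-2-[4-(benzyloxy)phenyl]chromane-3,4-diol
Product: 15 (2R,3S,4S)-3,5,7-tris(benzyloxy)-6,8-bis[4-(benzyloxy)benzyl]-2-[4-(benzyloxy)phenyl]chroman-4-ol, via stannylene acetal 14 (not isolated)
Conditions: Bu2SnO (1.1 equiv), toluene, reflux (Dean–Stark); then BnBr (1.3 equiv), CsF (1.5 equiv), DMF, rt
Reagents that add atoms: dibutyltin oxide, CCCC[Sn](=O)CCCC (atoms retained in 14 only); benzyl bromide, BrCc1ccccc1
Why: Stannylene-acetal-mediated regioselective alkylation of a cis-1,2-diol; the tin acetal activates the equatorial oxygen, here O3, which is also the less hindered one because O4 is pseudo-axial and peri to the C5 benzyloxy group. Fluoride activation allows the alkylation at rt.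

Step 8
Reactants: 15 (2R,3S,4S)-3,5,7-tris(benzyloxy)-6,8-bis[4-(benzyloxy)benzyl]-2-[4-(benzyloxy)phenyl]chroman-4-ol
Product: 16 (2R,3R)-3,5,7-tris(benzyloxy)-6,8-bis[4-(benzyloxy)benzyl]-2-[4-(benzyloxy)phenyl]chroman-4-one
Conditions: Dess–Martin periodinane (1.5 equiv), NaHCO3, CH2Cl2, 0 °C to rt
Reagents that add atoms: none
Why: Dess–Martin oxidation of the only free hydroxyl to the C4 ketone under buffered, non-enolising conditions. With O3 capped, neither glycol cleavage nor oxidation at C3 can occur, and C2 and C3 keep their configuration (C3 becomes R by priority change only).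

Step 9
Reactants: 16 (2R,3R)-3,5,7-tris(benzyloxy)-6,8-bis[4-(benzyloxy)benzyl]-2-[4-(benzyloxy)phenyl]chroman-4-one
Product: 17 gericudranin D
Conditions: H2 (1 atm), 10% Pd/C, THF/MeOH, rt
Reagents that add atoms: none
Why: Hydrogenolysis of the five aryl benzyl ethers and of the secondary alkyl benzyl ether at O3 under neutral conditions. The C4 carbonyl, deactivated by conjugation with ring A and by the hydrogen bond to the emerging C5 hydroxyl, and the diarylmethane C–C bonds should persist if the reaction is stopped once debenzylation is complete.

## Compound list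

1 | 2,4,6-trihydroxybenzaldehyde | O=Cc1c(O)cc(O)cc1O | starting material
2 | 4-(benzyloxy)-2,6-dihydroxybenzaldehyde | O=Cc1c(O)cc(OCc2ccccc2)cc1O | intermediate (not isolated)
3 | 2,4-bis(benzyloxy)-6-hydroxybenzaldehyde | O=Cc1c(O)cc(OCc2ccccc2)cc1OCc1ccccc1 | intermediate
4 | [4-(benzyloxy)phenyl]methanol | OCc1ccc(OCc2ccccc2)cc1 | starting material
5 | 4,6-bis(benzyloxy)-3-[4-(benzyloxy)benzyl]-2-hydroxybenzaldehyde | O=Cc1c(O)c(Cc2ccc(OCc3ccccc3)cc2)c(OCc2ccccc2)cc1OCc1ccccc1 | intermediate (not isolated)
6 | 2,4-bis(benzyloxy)-3-[4-(benzyloxy)benzyl]-6-hydroxybenzaldehyde | O=Cc1c(O)cc(OCc2ccccc2)c(Cc2ccc(OCc3ccccc3)cc2)c1OCc1ccccc1 | intermediate (not isolated)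
7 | 4,6-bis(benzyloxy)-3,5-bis[4-(benzyloxy)benzyl]-2-hydroxybenzaldehyde | O=Cc1c(O)c(Cc2ccc(OCc3ccccc3)cc2)c(OCc2ccccc2)c(Cc2ccc(OCc3ccccc3)cc2)c1OCc1ccccc1 | intermediate
8 | 4-(benzyloxy)benzaldehyde | O=Cc1ccc(OCc2ccccc2)cc1 | starting material
9 | (triphenylphosphoranylidene)acetaldehyde | O=CC=P(c1ccccc1)(c1ccccc1)c1ccccc1 | starting material
10 | (E)-3-[4-(benzyloxy)phenyl]prop-2-enal | O=C/C=C/c1ccc(OCc2ccccc2)cc1 | intermediate
11 | (2R)-5,7-bis(benzyloxy)-6,8-bis[4-(benzyloxy)benzyl]-2-[4-(benzyloxy)phenyl]-2H-chromene-3-carbaldehyde | O=CC1=Cc2c(OCc3ccccc3)c(Cc3ccc(OCc4ccccc4)cc3)c(OCc3ccccc3)c(Cc3ccc(OCc4ccccc4)cc3)c2O[C@@H]1c1ccc(OCc2ccccc2)cc1 | intermediate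
12 | (2S)-5,7-bis(benzyloxy)-6,8-bis[4-(benzyloxy)benzyl]-2-[4-(benzyloxy)phenyl]-2H-chromene | C1=Cc2c(OCc3ccccc3)c(Cc3ccc(OCc4ccccc4)cc3)c(OCc3ccccc3)c(Cc3ccc(OCc4ccccc4)cc3)c2O[C@@H]1c1ccc(OCc2ccccc2)cc1 | intermediate
13 | (2R,3S,4S)-5,7-bis(benzyloxy)-6,8-bis[4-(benzyloxy)benzyl]-2-[4-(benzyloxy)phenyl]chromane-3,4-diol | O[C@H]1c2c(OCc3ccccc3)c(Cc3ccc(OCc4ccccc4)cc3)c(OCc3ccccc3)c(Cc3ccc(OCc4ccccc4)cc3)c2O[C@H](c2ccc(OCc3ccccc3)cc2)[C@H]1O | intermediate
14 | 3,4-O-dibutylstannylene acetal of 13 | CCCC[Sn]3(CCCC)O[C@H]1c2c(OCc4ccccc4)c(Cc4ccc(OCc5ccccc5)cc4)c(OCc4ccccc4)c(Cc4ccc(OCc5ccccc5)cc4)c2O[C@H](c2ccc(OCc4ccccc4)cc2)[C@H]1O3 | intermediate (not isolated)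
15 | (2R,3S,4S)-3,5,7-tris(benzyloxy)-6,8-bis[4-(benzyloxy)benzyl]-2-[4-(benzyloxy)phenyl]chroman-4-ol | O[C@H]1c2c(OCc3ccccc3)c(Cc3ccc(OCc4ccccc4)cc3)c(OCc3ccccc3)c(Cc3ccc(OCc4ccccc4)cc3)c2O[C@H](c2ccc(OCc3ccccc3)cc2)[C@H]1OCc1ccccc1 | intermediate
16 | (2R,3R)-3,5,7-tris(benzyloxy)-6,8-bis[4-(benzyloxy)benzyl]-2-[4-(benzyloxy)phenyl]chroman-4-one | O=C1c2c(OCc3ccccc3)c(Cc3ccc(OCc4ccccc4)cc3)c(OCc3ccccc3)c(Cc3ccc(OCc4ccccc4)cc3)c2O[C@H](c2ccc(OCc3ccccc3)cc2)[C@H]1OCc1ccccc1 | intermediate
17 | gericudranin D, (2R,3R)-3,5,7-trihydroxy-6,8-bis(4-hydroxybenzyl)-2-(4-hydroxyphenyl)chroman-4-one | O=C1c2c(O)c(Cc3ccc(O)cc3)c(O)c(Cc3ccc(O)cc3)c2O[C@H](c2ccc(O)cc2)[C@H]1O | target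

## Step count and least certain steps

Total: 9 steps. Longest linear sequence: 8 steps (steps 1, 2, 4, 5, 6, 7, 8, 9, from 1); step 3 is the one-step side branch.

**Step 4 (key step).** The most likely failure is low conversion. The iminium ion of the donor-substituted enal 10 is a weak electrophile, the phenol of 7 is flanked by a benzyl group and its aldehyde by a benzyloxy group, and the oxa-Michael addition is reversible, so the adduct may revert faster than the aldol closes. A slow reaction also leaves time for erosion of the enantiomeric purity by reopening at O1–C2. Fallback: setting out from 3 and 10, the same amine-catalysed domino is run on the less hindered salicylaldehyde 3 to give (2R)-5,7-bis(benzyloxy)-2-[4-(benzyloxy)phenyl]-2H-chromene-3-carbaldehyde F1. The two benzyl groups are then introduced afterwards at C6 and C8, the only arene positions of F1 activated by three oxygen donors, by the Friedel–Crafts benzylation of step 2 with two equivalents of 4 and Sc(OTf)3; the electron-withdrawing 3-formyl group should disfavour ionisation at C2 under the Lewis acid. The route is rejoined at 11.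

**Step 5.** The most likely failure is loss of configurational purity at C2 at the temperature needed for CO extrusion, through reversible electrocyclic opening of the 2H-pyran ring at O1–C2, which the donor groups on ring A and ring B facilitate. Migration of the alkene towards O1 by a rhodium hydride is a second risk. Fallback: setting out from 11, the aldehyde is oxidised under Pinnick conditions (NaClO2, NaH2PO4, 2-methyl-2-butene) to (2R)-5,7-bis(benzyloxy)-6,8-bis[4-(benzyloxy)benzyl]-2-[4-(benzyloxy)phenyl]-2H-chromene-3-carboxylic acid F2. This cinnamic-type acid is converted by a catalytic Hunsdiecker bromodecarboxylation (NBS, LiOAc cat., MeCN/H2O, rt) into (2R)-5,7-bis(benzyloxy)-6,8-bis[4-(benzyloxy)benzyl]-2-[4-(benzyloxy)phenyl]-3-bromo-2H-chromene F3. The bromide is removed with Bu3SnH and Pd(PPh3)4 (zerovalent palladium) in THF at rt to rejoin the route at 12, with all operations at or near rt.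

**Step 2.** The most likely failure is incomplete second alkylation at the position lying between two benzyloxy groups. Self-condensation of the benzylic cation on the anisole-type rings already installed, and acid-induced migration of O-benzyl groups, may accompany it. Fallback: the order of C- and O-benzylation is inverted, setting out from 1 and 4. The free triol 1, a stronger and less hindered nucleophile with no benzyl ethers exposed to acid, is alkylated twice with 4 under the same catalysis to give 3,5-bis[4-(benzyloxy)benzyl]-2,4,6-trihydroxybenzaldehyde F4. This is then O-benzylated (BnBr, K2CO3, DMF) with the chelated ortho phenol spared, rejoining the route at 7.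

**Step 7.** The most likely failure is alkylation at the wrong oxygen, or ionisation of the very electron-rich benzylic C4–O bond while the tin acetal is formed at reflux. Fallback: the protection is omitted and, setting out from 13, the diol is oxidised directly with activated MnO2 (CH2Cl2, rt), which attacks only the benzylic carbinol, to give (2R,3R)-5,7-bis(benzyloxy)-6,8-bis[4-(benzyloxy)benzyl]-2-[4-(benzyloxy)phenyl]-3-hydroxychroman-4-one F5. Hydrogenolysis as in step 9 then rejoins the route at 17. This shorter variant is not the first choice because a cis-glycol may be cleaved on the MnO2 surface.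

**Step 9.** The most likely failure is over-reduction while the slower alkyl benzyl ether at O3 is still being cleaved: hydrogenolysis of the benzylic C2–O1 bond, opening ring C, or reduction of the C4 carbonyl. Fallback: setting out from 16, the benzyl ethers are cleaved by Lewis acid instead of hydrogen, with BCl3 and pentamethylbenzene as cation scavenger in CH2Cl2 at −78 °C, giving 17 directly; no new intermediate is involved.

## Further compounds

F1 | step 4 | (2R)-5,7-bis(benzyloxy)-2-[4-(benzyloxy)phenyl]-2H-chromene-3-carbaldehyde | O=CC1=Cc2c(OCc3ccccc3)cc(OCc3ccccc3)cc2O[C@@H]1c1ccc(OCc2ccccc2)cc1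
F2 | step 5 | (2R)-5,7-bis(benzyloxy)-6,8-bis[4-(benzyloxy)benzyl]-2-[4-(benzyloxy)phenyl]-2H-chromene-3-carboxylic acid | OC(=O)C1=Cc2c(OCc3ccccc3)c(Cc3ccc(OCc4ccccc4)cc3)c(OCc3ccccc3)c(Cc3ccc(OCc4ccccc4)cc3)c2O[C@@H]1c1ccc(OCc2ccccc2)cc1
F3 | step 5 | (2R)-5,7-bis(benzyloxy)-6,8-bis[4-(benzyloxy)benzyl]-2-[4-(benzyloxy)phenyl]-3-bromo-2H-chromene | BrC1=Cc2c(OCc3ccccc3)c(Cc3ccc(OCc4ccccc4)cc3)c(OCc3ccccc3)c(Cc3ccc(OCc4ccccc4)cc3)c2O[C@@H]1c1ccc(OCc2ccccc2)cc1
F4 | step 2 | 3,5-bis[4-(benzyloxy)benzyl]-2,4,6-trihydroxybenzaldehyde | O=Cc1c(O)c(Cc2ccc(OCc3ccccc3)cc2)c(O)c(Cc2ccc(OCc3ccccc3)cc2)c1O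
F5 | step 7 | (2R,3R)-5,7-bis(benzyloxy)-6,8-bis[4-(benzyloxy)benzyl]-2-[4-(benzyloxy)phenyl]-3-hydroxychroman-4-one | O=C1c2c(OCc3ccccc3)c(Cc3ccc(OCc4ccccc4)cc3)c(OCc3ccccc3)c(Cc3ccc(OCc4ccccc4)cc3)c2O[C@H](c2ccc(OCc3ccccc3)cc2)[C@H]1O
F0 | step 9 | none | none
A1 | alternative 1 | 2,4-bis[4-(benzyloxy)benzyl]-3,5-bis(triisopropylsilyloxy)phenol | Oc1cc(O[Si](C(C)C)(C(C)C)C(C)C)c(Cc2ccc(OCc3ccccc3)cc2)c(O[Si](C(C)C)(C(C)C)C(C)C)c1Cc1ccc(OCc2ccccc2)cc1
A2 | alternative 1 | 2-[4-(benzyloxy)benzyl]-3-(triisopropylsilyloxy)cyclobut-2-en-1-one | O=C1CC(O[Si](C(C)C)(C(C)C)C(C)C)=C1Cc1ccc(OCc2ccccc2)cc1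
A3 | alternative 1 | 1-(benzyloxy)-4-[3-(triisopropylsilyloxy)prop-2-yn-1-yl]benzene | CC(C)[Si](C(C)C)(C(C)C)OC#CCc1ccc(OCc2ccccc2)cc1
A4 | alternative 2 | (2R,3R)-3-acetoxy-5,7-bis(benzyloxy)-6,8-bis[4-(benzyloxy)benzyl]-2-[4-(benzyloxy)phenyl]chroman-4-one | O=C1c2c(OCc3ccccc3)c(Cc3ccc(OCc4ccccc4)cc3)c(OCc3ccccc3)c(Cc3ccc(OCc4ccccc4)cc3)c2O[C@H](c2ccc(OCc3ccccc3)cc2)[C@H]1OC(C)=O
A5 | alternative 2 | (2R,3R)-2-acetoxy-3-{3,5-bis(benzyloxy)-2,4-bis[4-(benzyloxy)benzyl]phenoxy}-3-[4-(benzyloxy)phenyl]propanoic acid | O=C(O)[C@H](OC(C)=O)[C@H](Oc1cc(OCc2ccccc2)c(Cc2ccc(OCc3ccccc3)cc2)c(OCc2ccccc2)c1Cc1ccc(OCc2ccccc2)cc1)c1ccc(OCc2ccccc2)cc1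
A6 | alternative 3 | (2S)-5,7-bis[4-(benzyloxy)benzyloxy]-6,8-bis[4-(benzyloxy)benzyl]-2-[4-(benzyloxy)phenyl]chroman-4-one | O=C1c2c(OCc3ccc(OCc4ccccc4)cc3)c(Cc3ccc(OCc4ccccc4)cc3)c(OCc3ccc(OCc4ccccc4)cc3)c(Cc3ccc(OCc4ccccc4)cc3)c2O[C@H](c2ccc(OCc3ccccc3)cc2)C1
A7 | alternative 3 | 2-diazo-1-{2,4,6-tris[4-(benzyloxy)benzyloxy]-3,5-bis[4-(benzyloxy)benzyl]phenyl}ethanone | [N-]=[N+]=CC(=O)c1c(OCc2ccc(OCc3ccccc3)cc2)c(Cc2ccc(OCc3ccccc3)cc2)c(OCc2ccc(OCc3ccccc3)cc2)c(Cc2ccc(OCc3ccccc3)cc2)c1OCc1ccc(OCc2ccccc2)cc1
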